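The route rests on disconnecting C9–C10, the bond between the quaternary C10 and the doubly allylic C9 in ring B (C5–C10). The precursor is monocyclic: ring A with a C1=C10 alkene, whose C5 carries the C6 silyloxy carbon and a E-C7=C8/E-C9=C11 dienyl phenyl sulfone. Iron-hydride hydrogen-atom transfer to C1 gives the C10 radical, which adds 6-exo to C9. One operation closes ring B, creates C9 and C10, fixes the trans fusion and leaves a C11 sulfone for Julia attachment of C12–C16. It exploits the axial C4 methyl (1,3 to C10) and the cis C7=C8 alkene as control elements. C5 and C6 come from a CBS reduction relayed by a [2,3]-Wittig shift.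

Key step: step 8

Remark on numbering: labdane numbering is used throughout. Ring A = C1–C5, C10. Ring B = C5–C10. C11–C16 is the side chain, C17 is the CH2O carbon on C8, C18/C19 sit on C4 and C20 sits on C10. The target is (5R,6S,9S,10S,13S), in the ent-labdane series.
Assumption: the (R,R)-ligand in step 9 is taken to deliver the (S)-diol. If the sense of induction is the opposite, the (S,S)-ligand is used.
Assumption: compounds 1, 3, 11 and 14 are taken as commercially available.

Step 1
Reactants: 1 2,4,4-trimethylcyclohex-2-en-1-one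
Product: 2 (S)-2,4,4-trimethylcyclohex-2-en-1-ol
Conditions: (R)-Me-CBS (10 mol %), BH3·SMe2, THF, −20 °C; aqueous work-up
Reagents that add atoms: none
Why: Corey–Bakshi–Shibata reduction, in which the alkenyl arm acts as the large group, so the (R)-catalyst should give the (S)-carbinol at C1, the only source of absolute configuration for the decalin.

Step 2
Reactants: 2 (S)-2,4,4-trimethylcyclohex-2-en-1-ol; 3 propargyl bromide
Product: 4 (S)-2,4,4-trimethylcyclohex-2-en-1-yl prop-2-yn-1-yl ether
Conditions: NaH, n-Bu4NI (cat.), THF, 0 °C → rt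
Reagents that add atoms: none
Why: Williamson etherification of the alkoxide with a primary propargylic bromide, which does not touch the C1 stereocentre.

Step 3
Reactants: 4 (S)-2,4,4-trimethylcyclohex-2-en-1-yl prop-2-yn-1-yl ether
Product: 6 (1R)-1-[(1R)-2,6,6-trimethylcyclohex-2-en-1-yl]but-2-yne-1,4-diol, via dilithium alkynolate 5 (not isolated)
Conditions: n-BuLi (2.4 equiv), THF, −78 → −20 °C; (CH2O)n, −20 °C → rt; H2O
Reagents that add atoms: formaldehyde (as paraformaldehyde), C=O
Why: [2,3]-Wittig rearrangement of the O-propargyl dianion, suprafacial across C1–C10=C5 so that the C1–O configuration is relayed to C5; the alkynyl group sits exo in the envelope transition state (away from C4Me2) and sets C6, and the surviving lithium acetylide is hydroxymethylated in the same flask to install C17.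

Step 4
Reactants: 6 (1R)-1-[(1R)-2,6,6-trimethylcyclohex-2-en-1-yl]but-2-yne-1,4-diol
Product: 7 (1R)-4-[(tert-butyldimethylsilyl)oxy]-1-[(1R)-2,6,6-trimethylcyclohex-2-en-1-yl]but-2-yn-1-ol
Conditions: TBSCl (1.05 equiv), imidazole, CH2Cl2, 0 °C
Reagents that add atoms: tert-butyldimethylsilyl chloride, CC(C)(C)[Si](C)(C)Cl
Why: Selective silylation, because the primary C17 alcohol should react much faster than the neopentyl-type secondary C6 carbinol.

Step 5
Reactants: 7 (1R)-4-[(tert-butyldimethylsilyl)oxy]-1-[(1R)-2,6,6-trimethylcyclohex-2-en-1-yl]but-2-yn-1-ol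
Product: 9 (1R,2Z)-4-[(tert-butyldimethylsilyl)oxy]-3-iodo-1-[(1R)-2,6,6-trimethylcyclohex-2-en-1-yl]but-2-en-1-ol, via cyclic alkenylalanate 8 (not isolated)
Conditions: Red-Al, THF, 0 °C → rt; I2, −78 → 0 °C; H2O work-up
Reagents that add atoms: iodine, II
Why: Alkoxide-directed trans-hydroalumination of the propargylic alcohol places Al on C8 in a five-membered alanate, and iodinolysis with retention should give the Z-iodide in which C6 and iodine are cis, the geometry ring B needs.

Step 6
Reactants: 9 (1R,2Z)-4-[(tert-butyldimethylsilyl)oxy]-3-iodo-1-[(1R)-2,6,6-trimethylcyclohex-2-en-1-yl]but-2-en-1-ol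
Product: 10 C6 triethylsilyl ether of 9 (Z-C8 iodide, C6-OTES, C17-OTBS)
Conditions: TESOTf, 2,6-lutidine, CH2Cl2, −40 → 0 °C
Reagents that add atoms: triethylsilyl triflate, CC[Si](CC)(CC)OS(=O)(=O)C(F)(F)F
Why: Silyl triflate protection of the hindered C6 alcohol, which blocks oxa-Michael closure onto the sulfone installed next; the small TES group limits the 1,3-diaxial strain later built up at C6.

Step 7
Reactants: 10 C6 triethylsilyl ether of 9; 11 phenyl vinyl sulfone
Product: 12 E-C7=C8/E-C9=C11 dienyl phenyl sulfone (C5, C6 as in 10; C6-OTES, C17-OTBS; ring-A C1=C10 alkene intact)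
Conditions: 11 (5 equiv), Pd(OAc)2 (10 mol %), n-Bu4NCl, K2CO3, DMF, 35 °C
Reagents that add atoms: none
Why: Mizoroki–Heck reaction under ligand-free phase-transfer conditions, with retention at C8 and β-hydride elimination to the E-vinyl sulfone; the excess of electron-poor alkene and the low temperature should favour intermolecular insertion over insertion of the hindered ring alkene.

Step 8
Reactants: 12 E-C7=C8/E-C9=C11 dienyl phenyl sulfone
Product: 13 trans-fused bicyclic sulfone (11-phenylsulfonyl, 6-OTES, 17-OTBS, C7=C8; C5, C6, C9, C10 as in 23)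
Conditions: Fe(acac)3 (50 mol %), PhSiH3 (3 equiv), EtOH–THF, 0.02 M, 60 °C, Ar
Reagents that add atoms: none
Why: An iron hydride formed from Fe(acac)3 and PhSiH3 transfers H• to C1 of the electron-rich C1=C10 alkene (Markovnikov MHAT); the nucleophilic tertiary C10 radical adds to C9, the β-carbon of the vinyl sulfone, and the α-sulfonyl C11 radical is reduced by Fe(II) and protonated by ethanol. The closest known reaction type is the iron-catalysed reductive olefin coupling (MHAT-initiated Giese addition) in its intramolecular form, for which vinyl sulfones are established acceptors. Ring B closes in the 6-exo-trig mode (C10 to C9, C11 exocyclic), while attack at C8 (5-endo) or at C11 (7-endo, α to sulfur) is stereoelectronically and polarity mismatched. C10 is controlled by C5 and C4: with the C5–C6 bond equatorial the acceptor reaches the radical along the equatorial trajectory, the axial face being screened by the axial C4 methyl, so that C20 becomes axial and anti to H5 (trans fusion). C9 is controlled by the E-C7=C8 alkene: only the s-trans-like rotamer of the dienyl sulfone avoids a clash between C11 and C6, and attack on it places C11 pseudo-equatorial, on the same face as C20. The step needs H• transfer to the isolated ring alkene in preference to the dienyl sulfone, which the electron-poor, sterically shielded diene and the fast intramolecular capture of the radical are expected to secure.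

Step 9
Reactants: 14 2-methyl-2-vinyloxirane (racemic isoprene monoxide)
Product: 15 (S)-2-methylbut-3-ene-1,2-diol
Conditions: [Pd2(dba)3]·CHCl3 (1 mol %), (R,R)-DACH-naphthyl bisphosphine ligand (3 mol %), Et3B (1 mol %), NaHCO3, CH2Cl2–H2O, rt
Reagents that add atoms: sodium hydrogencarbonate, [Na+].OC([O-])=O
Why: Palladium-catalysed dynamic kinetic asymmetric allylic substitution (Tsuji–Trost type), in which the π-allyl diastereomers equilibrate, boron ties hydrogencarbonate to the alkoxide and directs it to the tertiary terminus, the ligand sets C13, and loss of CO2 leaves the diol.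

Step 10
Reactants: 15 (S)-2-methylbut-3-ene-1,2-diol
Product: 16 (S)-2-methyl-1,2-bis[(triethylsilyl)oxy]but-3-ene
Conditions: TESOTf (2.4 equiv), 2,6-lutidine, CH2Cl2, 0 °C
Reagents that add atoms: triethylsilyl triflate, CC[Si](CC)(CC)OS(=O)(=O)C(F)(F)F
Why: Exhaustive silylation with a silyl triflate, which is reactive enough for the tertiary allylic alcohol and leaves C13 untouched.

Step 11
Reactants: 16 (S)-2-methyl-1,2-bis[(triethylsilyl)oxy]but-3-ene
Product: 17 (S)-2-methyl-2-[(triethylsilyl)oxy]but-3-enal
Conditions: (COCl)2, DMSO, CH2Cl2, −78 → −35 °C; Et3N, → 0 °C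
Reagents that add atoms: none
Why: Swern oxidation applied directly to the silyl ether, in which the activated sulfonium reagent cleaves and oxidises the primary TES ether selectively while the tertiary TES ether stays; the aldehyde has no α-hydrogen, so C13 cannot epimerise.

Step 12
Reactants: 13 trans-fused bicyclic sulfone; 17 (S)-2-methyl-2-[(triethylsilyl)oxy]but-3-enal
Product: 20 C12-acetoxy C11-phenylsulfonyl adduct (mixture at C11/C12; all other centres as in 23), via lithiated sulfone 18 (not isolated), via lithium alkoxide adduct 19 (not isolated)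
Conditions: n-BuLi, THF, −78 °C; 17; Ac2O, −78 °C → rt
Reagents that add atoms: acetic anhydride, CC(=O)OC(C)=O
Why: Addition stage of the Julia–Lythgoe olefination, in which the C11 sulfonyl carbanion adds to the non-enolisable aldehyde and the alkoxide is trapped in situ as the acetate; the new C11/C12 centres are erased in the next step.

Step 13
Reactants: 20 C12-acetoxy C11-phenylsulfonyl adduct
Product: 21 (11E)-6-OTES-13-OTES-17-OTBS labda-7,11,14-triene (all centres as in 23)
Conditions: 6 % Na(Hg), Na2HPO4, MeOH–THF, −20 °C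
Reagents that add atoms: none
Why: Reductive elimination stage of the Julia–Lythgoe olefination, in which all diastereomers should converge on the E-C11=C12 alkene because the intermediate equilibrates to the less hindered geometry between the branched C9 and C13.

Step 14
Reactants: 21 (11E)-6-OTES-13-OTES-17-OTBS labda-7,11,14-triene
Product: 22 (5R,6S,9S,10S,13S,11E)-labda-7,11,14-triene-6,13,17-triol
Conditions: TBAF, THF, rt → 45 °C
Reagents that add atoms: none
Why: Fluoride-mediated global desilylation under non-acidic conditions, which spares the acid-labile tertiary bis-allylic alcohol.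

Step 15
Reactants: 22 (5R,6S,9S,10S,13S,11E)-labda-7,11,14-triene-6,13,17-triol
Product: 23 (5R,6S,9S,10S,13S,11E)-6,17-diacetoxy-13-hydroxylabda-7,11,14-triene (target)
Conditions: Ac2O, pyridine, DMAP (cat.), CH2Cl2, 0 °C → rt
Reagents that add atoms: acetic anhydride, CC(=O)OC(C)=O
Why: Chemoselective acylation, in which the primary C17 and secondary C6 alcohols should be acetylated while the tertiary C13 alcohol is too hindered to react under these conditions.

Compound list
1 | 2,4,4-trimethylcyclohex-2-en-1-one | O=C1CCC(C)(C)C=C1C | starting material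
2 | (S)-2,4,4-trimethylcyclohex-2-en-1-ol | O[C@H]1CCC(C)(C)C=C1C | intermediate
3 | propargyl bromide | C#CCBr | starting material
4 | (S)-2,4,4-trimethylcyclohex-2-en-1-yl prop-2-yn-1-yl ether | C#CCO[C@H]1CCC(C)(C)C=C1C | intermediate
5 | O,C-dilithio derivative of (1R)-1-[(1R)-2,6,6-trimethylcyclohex-2-en-1-yl]prop-2-yn-1-ol | [Li]C#C[C@H](O[Li])[C@@H]1C(C)(C)CCC=C1C | intermediate
6 | (1R)-1-[(1R)-2,6,6-trimethylcyclohex-2-en-1-yl]but-2-yne-1,4-diol | OCC#C[C@H](O)[C@@H]1C(C)(C)CCC=C1C | intermediate
7 | (1R)-4-[(tert-butyldimethylsilyl)oxy]-1-[(1R)-2,6,6-trimethylcyclohex-2-en-1-yl]but-2-yn-1-ol | CC(C)(C)[Si](C)(C)OCC#C[C@H](O)[C@@H]1C(C)(C)CCC=C1C | intermediate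
8 | sodium cyclic alkenylalanate (Al on C8, O on C6, two 2-methoxyethoxy ligands) | [Na+].COCCO[Al-]1(OCCOC)O[C@H]([C@@H]2C(C)(C)CCC=C2C)C=C1CO[Si](C)(C)C(C)(C)C | intermediate
9 | (1R,2Z)-4-[(tert-butyldimethylsilyl)oxy]-3-iodo-1-[(1R)-2,6,6-trimethylcyclohex-2-en-1-yl]but-2-en-1-ol | CC(C)(C)[Si](C)(C)OC/C(I)=C/[C@H](O)[C@@H]1C(C)(C)CCC=C1C | intermediate
10 | C6 triethylsilyl ether of 9 | CC(C)(C)[Si](C)(C)OC/C(I)=C/[C@H](O[Si](CC)(CC)CC)[C@@H]1C(C)(C)CCC=C1C | intermediate
11 | phenyl vinyl sulfone | C=CS(=O)(=O)c1ccccc1 | starting material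
12 | E-C7=C8/E-C9=C11 dienyl phenyl sulfone | CC(C)(C)[Si](C)(C)OC/C(/C=C/S(=O)(=O)c1ccccc1)=C/[C@H](O[Si](CC)(CC)CC)[C@@H]2C(C)(C)CCC=C2C | intermediate
13 | trans-fused bicyclic C11 phenyl sulfone | O=S(=O)(c1ccccc1)C[C@@H]2C(CO[Si](C)(C)C(C)(C)C)=C[C@H](O[Si](CC)(CC)CC)[C@@H]3C(C)(C)CCC[C@@]23C | intermediate
14 | 2-methyl-2-vinyloxirane (racemic) | CC1(C=C)CO1 | starting material
15 | (S)-2-methylbut-3-ene-1,2-diol | C=C[C@](C)(O)CO | intermediate
16 | (S)-2-methyl-1,2-bis[(triethylsilyl)oxy]but-3-ene | C=C[C@](C)(O[Si](CC)(CC)CC)CO[Si](CC)(CC)CC | intermediate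
17 | (S)-2-methyl-2-[(triethylsilyl)oxy]but-3-enal | C=C[C@](C)(O[Si](CC)(CC)CC)C=O | intermediate
18 | C11-lithiated sulfone | [Li]C(S(=O)(=O)c1ccccc1)[C@@H]2C(CO[Si](C)(C)C(C)(C)C)=C[C@H](O[Si](CC)(CC)CC)[C@@H]3C(C)(C)CCC[C@@]23C | intermediate
19 | lithium C12 alkoxide adduct (mixture at C11/C12) | C=C[C@](C)(O[Si](CC)(CC)CC)C(O[Li])C(S(=O)(=O)c1ccccc1)[C@@H]2C(CO[Si](C)(C)C(C)(C)C)=C[C@H](O[Si](CC)(CC)CC)[C@@H]3C(C)(C)CCC[C@@]23C | intermediate
20 | C12-acetoxy C11-phenylsulfonyl adduct (mixture at C11/C12) | C=C[C@](C)(O[Si](CC)(CC)CC)C(OC(C)=O)C(S(=O)(=O)c1ccccc1)[C@@H]2C(CO[Si](C)(C)C(C)(C)C)=C[C@H](O[Si](CC)(CC)CC)[C@@H]3C(C)(C)CCC[C@@]23C | intermediate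
21 | (11E)-6-OTES-13-OTES-17-OTBS labda-7,11,14-triene | C=C[C@](C)(O[Si](CC)(CC)CC)/C=C/[C@@H]1C(CO[Si](C)(C)C(C)(C)C)=C[C@H](O[Si](CC)(CC)CC)[C@@H]2C(C)(C)CCC[C@@]12C | intermediate
22 | (5R,6S,9S,10S,13S,11E)-labda-7,11,14-triene-6,13,17-triol | C=C[C@](C)(O)/C=C/[C@@H]1C(CO)=C[C@H](O)[C@@H]2C(C)(C)CCC[C@@]12C | intermediate
23 | (5R,6S,9S,10S,13S,11E)-6,17-diacetoxy-13-hydroxylabda-7,11,14-triene | C=C[C@](C)(O)/C=C/[C@@H]1C(COC(C)=O)=C[C@H](OC(C)=O)[C@@H]2C(C)(C)CCC[C@@]12C | target

Total step count: 15. Longest linear sequence: 12 (steps 1–8 and 12–15).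

Steps most likely to fail

Step 8. Three things may go wrong:
- Hydrogen-atom transfer may go to the dienyl sulfone instead of the ring alkene.
- Reversible hydrogen abstraction may move the ring double bond to C5=C10 and erase C5.
- Facial selectivity at the C10 radical may be poor.

The fallback separates radical generation from the acceptor. It sets out from 10 and returns at 13. Mukaiyama hydration of 10 (Mn(dpm)3, PhSiH3, O2), where the ring alkene is the only electron-rich alkene, would give the C10 tertiary alcohol F1. Heck coupling of F1 with 11 as in step 7, now with no ring alkene left to interfere, would give the hydroxy dienyl sulfone F2. Acylation with methyl chlorooxoacetate would give the methyl oxalate F3, and hydrolysis with CsOH the caesium oxalate F4. Visible-light photoredox decarboxylation (iridium photocatalyst, DME–DMF, H2O) would then generate the same C10 radical without any metal hydride and close ring B to 13.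

Step 7. The alkenyl-palladium intermediate may insert the ring C1=C10 alkene (5-exo carbopalladation) faster than the external vinyl sulfone. The C7=C8 geometry may also scramble. The fallback avoids palladium. It sets out from 10 and returns at 12. Iodine–lithium exchange (t-BuLi, Et2O, −78 °C) and formylation with DMF would give the Z-enal F5. A Horner–Wadsworth–Emmons reaction of F5 with diethyl (phenylsulfonyl)methylphosphonate (NaH, THF) would then give 12.

Step 12. Addition of the hindered C11 carbanion to the α-quaternary aldehyde may be slow and reversible, so that retro-addition or proton transfer wins before the acetate trap. The fallback reverses the polarity of the two partners. It sets out from 13 and 15 and returns at 21, so step 13 is skipped.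
- Aldehyde partner: lithiation of 13 and oxidative desulfonylation with bis(trimethylsilyl) peroxide would give the C11 aldehyde F6.
- Sulfone partner: Mitsunobu reaction of 15 with 1-phenyl-1H-tetrazole-5-thiol would give the hydroxy sulfide F7, TESOTf the silyl ether sulfide F8, and molybdate/H2O2 the tetrazolyl sulfone F9.
- Coupling: Julia–Kocienski olefination of premetalated F9 (KHMDS, THF, −78 °C) with F6 would give 21 directly.

Further compounds
F1 | step 8 | C10 tertiary alcohol of the Z-iodide (mixture at C10) | CC(C)(C)[Si](C)(C)OC/C(I)=C/[C@H](O[Si](CC)(CC)CC)[C@@H]1C(C)(C)CCCC1(C)O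
F2 | step 8 | C10 hydroxy dienyl phenyl sulfone | CC(C)(C)[Si](C)(C)OC/C(/C=C/S(=O)(=O)c1ccccc1)=C/[C@H](O[Si](CC)(CC)CC)[C@@H]2C(C)(C)CCCC2(C)O
F3 | step 8 | C10 methyl oxalate | CC(C)(C)[Si](C)(C)OC/C(/C=C/S(=O)(=O)c1ccccc1)=C/[C@H](O[Si](CC)(CC)CC)[C@@H]2C(C)(C)CCCC2(C)OC(=O)C(=O)OC
F4 | step 8 | C10 caesium oxalate | CC(C)(C)[Si](C)(C)OC/C(/C=C/S(=O)(=O)c1ccccc1)=C/[C@H](O[Si](CC)(CC)CC)[C@@H]2C(C)(C)CCCC2(C)OC(=O)C(=O)[O-].[Cs+]
F5 | step 7 | Z-enal (C9 aldehyde cis to C6) | CC(C)(C)[Si](C)(C)OC/C(C=O)=C/[C@H](O[Si](CC)(CC)CC)[C@@H]1C(C)(C)CCC=C1C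
F6 | step 12 | bicyclic C11 aldehyde | O=C[C@@H]1C(CO[Si](C)(C)C(C)(C)C)=C[C@H](O[Si](CC)(CC)CC)[C@@H]2C(C)(C)CCC[C@@]12C
F7 | step 12 | (S)-2-methyl-1-[(1-phenyl-1H-tetrazol-5-yl)sulfanyl]but-3-en-2-ol | C=C[C@](C)(O)CSc1nnnn1-c1ccccc1
F8 | step 12 | triethylsilyl ether of F7 | C=C[C@](C)(O[Si](CC)(CC)CC)CSc1nnnn1-c1ccccc1
F9 | step 12 | tetrazolyl sulfone of F8 | C=C[C@](C)(O[Si](CC)(CC)CC)CS(=O)(=O)c1nnnn1-c1ccccc1
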